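**Retrosynthetic overview**

- Enabling feature: the O1–C2(=O) unit of the furan-2,4-dione (tetronic acid) ring is one molecule of CO2. C3 lies between the C4 ring carbonyl and the side-chain ketone, so it is a 1,3-dicarbonyl carbon that is nucleophilic under soft enolisation. C5, alpha to C4, carries the CH2OH arm, whose oxygen can be the leaving group of a C5–C6 oxirane.
- Key disconnection: target ⇒ CO2 + (R)-15-methyl-1-(oxiran-2-yl)hexadecane-1,3-dione, a formal (3+2) carboxylative annulation. It makes C2–C3 by carboxylation and O1–C5 by SN2 opening with inversion (R oxirane to 5S), and frees the primary alcohol without protecting groups.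
- Epoxy diketone ⇒ crossed Claisen condensation of the kinetic enolate of 14-methylpentadecan-2-one with methyl (R)-glycidate; methyl ketone ⇒ 13-methyltetradecanoic acid + MeLi.
- Ring order: the only ring of the target, the five-membered lactone, is closed in the last step; the oxirane is a temporary ring bought with the glycidate and consumed there.

Key step: step 3

Remark: 13-methyltetradecanoic acid and methyl (R)-glycidate are taken as commercial; 3-acyltetronic acids are mixtures of enol tautomers, and the product is written in the 4-hydroxy form.

**Route**

Step 1
Reactants: 1 13-methyltetradecanoic acid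
Product: 3 14-methylpentadecan-2-one, via dilithium gem-diolate 2 (not isolated)
Conditions: MeLi (2.2 equiv), Et2O, 0 °C to rt; then H2O, 0 °C
Reagents that add atoms: methyllithium, [Li]C
Why: Addition of an organolithium to a lithium carboxylate should stop at the dilithium gem-diolate 2, which resists a second addition and collapses to the methyl ketone only on aqueous quench.

Step 2
Reactants: 3 14-methylpentadecan-2-one; 4 methyl (R)-oxirane-2-carboxylate (methyl (R)-glycidate)
Product: 6 (R)-15-methyl-1-(oxiran-2-yl)hexadecane-1,3-dione, via lithium enolate 5 (not isolated)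
Conditions: 3 (2.0 equiv), LiN(iPr)2 (2.0 equiv), THF, −78 °C; then 4 (1.0 equiv), −78 to −40 °C; AcOH, −78 °C; rapid filtration through deactivated silica
Reagents that add atoms: none
Why: In this crossed Claisen condensation, kinetic deprotonation on the CH3 side gives enolate 5, which at low temperature should attack the activated ester carbonyl of 4 rather than the oxirane, while the second equivalent of enolate deprotonates the product diketone and drives the reaction; the oxirane C–H is not enolisable, so the R configuration is carried over unchanged.

Step 3
Reactants: 6 (R)-15-methyl-1-(oxiran-2-yl)hexadecane-1,3-dione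
Product: 8 (5S)-4-hydroxy-5-(hydroxymethyl)-3-(13-methyltetradecanoyl)furan-2(5H)-one, via magnesium carboxylate chelate 7 (not isolated)
Conditions: CO2 (10 bar), Mg(OTf)2 (2.2 equiv), iPr2NEt (3.5 equiv), MeCN (0.05 M), 0 °C to rt; then 1 M HCl
Reagents that add atoms: carbon dioxide, O=C=O
Why: Proposed new method: soft enolisation by amine and divalent magnesium should give the six-membered magnesium chelate of the 1,3-diketone, whose central carbon C3 is carboxylated reversibly by CO2 (as in magnesium-mediated carboxylation of active methylene compounds with CO2), after which the magnesium-bound carboxylate 7 opens the neighbouring oxirane at C5 by intramolecular SN2 attack (as in the cyclisation of epoxy acids to hydroxy lactones) and frees the C6 alkoxide that becomes the CH2OH group, so that overall a three-carbon unit that is nucleophilic at C3 and electrophilic at C5 adds across the C=O of CO2 in a formal (3+2) annulation with every atom of 6 and of CO2 retained. The closest known reaction type for this pair of bonds is the silver-catalysed incorporation of CO2 into conjugated ynones that gives 5-ylidene tetronic acids, here transposed from an alkyne to an oxirane as the electrophile. The furan-2,4-dione ring closes in the 5-exo-tet mode (the breaking C5–O bond is exocyclic), which should be preferred over 6-endo attack at the terminal CH2. The single stereocentre C5 is not created but inverted: backside displacement converts the R oxirane carbon into 5S, so the configuration derives from methyl (R)-glycidate. The step needs chemoselectivity for the carboxylate oxygen over the side-chain enolate oxygen (which would give a furan-3(2H)-one) and regioselectivity for C5 over C6; the chelate holds both diketone oxygens on magnesium in a U-shaped geometry in which the side-chain oxygen cannot reach C5 while the carboxylate on C3 lies next to it, the halide-free medium suppresses a cyclic-carbonate pathway that would retain C5, and formation of the strongly stabilised 3-acyltetronate chelate should make the cascade irreversible.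

**Compound list**

1 | 13-methyltetradecanoic acid | CC(C)CCCCCCCCCCCC(=O)O | starting material
2 | dilithium 14-methylpentadecane-2,2-bis(olate) | CC(C)CCCCCCCCCCCC(C)([O-])[O-].[Li+].[Li+] | intermediate
3 | 14-methylpentadecan-2-one | CC(C)CCCCCCCCCCCC(C)=O | intermediate
4 | methyl (R)-oxirane-2-carboxylate | COC(=O)[C@H]1CO1 | starting material
5 | lithium 14-methylpentadec-1-en-2-olate | CC(C)CCCCCCCCCCCC(=C)[O-].[Li+] | intermediate
6 | (R)-15-methyl-1-(oxiran-2-yl)hexadecane-1,3-dione | CC(C)CCCCCCCCCCCC(=O)CC(=O)[C@H]1CO1 | intermediate
7 | magnesium salt of the C3-carboxylated diketone dianion, (R)-oxirane intact (drawn as the carbanion resonance form) | CC(C)CCCCCCCCCCCC(=O)[C-](C(=O)[O-])C(=O)[C@H]1CO1.[Mg+2] | intermediate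
8 | (5S)-4-hydroxy-5-(hydroxymethyl)-3-(13-methyltetradecanoyl)furan-2(5H)-one | CC(C)CCCCCCCCCCCC(=O)C1=C(O)[C@H](CO)OC1=O | target

**Step count and risks**

Total step count: 3. Longest linear sequence: 3 steps (1 → 3 → 6 → 8).

Steps most likely to fail:

1. Step 3. Carboxylation of the chelated diketonate may be too slow or too unfavourable. O-alkylation of the diketonate oxygen by the oxirane, opening at the terminal carbon, or a retentive path through a cyclic carbonate could then take over, with loss of material or of enantiopurity. The fallback uses the established Dieckmann route, sets out from 1 and returns at 8. Acid 1 is condensed with 2,2-dimethyl-1,3-dioxane-4,6-dione (DCC, DMAP, CH2Cl2) to give 5-(1-hydroxy-13-methyltetradecylidene)-2,2-dimethyl-1,3-dioxane-4,6-dione F1. Commercial methyl (S)-2,2-dimethyl-1,3-dioxolane-4-carboxylate is hydrolysed (aq AcOH) to methyl (S)-2,3-dihydroxypropanoate F2, which is tritylated at the primary hydroxyl (TrCl, pyridine) to methyl (S)-2-hydroxy-3-(trityloxy)propanoate F3. Heating F1 with F3 in toluene (acylketene trapping) should give methyl (S)-2-[(15-methyl-3-oxohexadecanoyl)oxy]-3-(trityloxy)propanoate F4. Dieckmann cyclisation (Bu4NF, THF, rt) should give (5S)-4-hydroxy-3-(13-methyltetradecanoyl)-5-[(trityloxy)methyl]furan-2(5H)-one F5. Acidic removal of the trityl group (aq TFA, CH2Cl2) then gives 8, with C5 retaining the glycerate configuration.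

2. Step 2. The enolate may attack the oxirane instead of the ester carbonyl, proton exchange may stall the acyl transfer, or the epoxy diketone may cyclise during quench and purification. The fallback reverses the polarity of the condensation, sets out from 4 and 1 and returns at 6. Ester 4 is converted with LiN(OMe)Me (from MeNHOMe·HCl and LiN(SiMe3)2, THF, −78 °C) into (R)-N-methoxy-N-methyloxirane-2-carboxamide F6. MeMgBr (THF, −78 °C) should then give (R)-1-(oxiran-2-yl)ethan-1-one F7. Acid 1 is activated as 1-(1H-benzotriazol-1-yl)-13-methyltetradecan-1-one F8 (benzotriazole, SOCl2, CH2Cl2). The lithium enolate of F7 (LiN(SiMe3)2, THF, −78 °C) is C-acylated by F8 to give 6.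

3. Step 1. The gem-diolate may collapse early and take up a second MeLi (tertiary alcohol formation), or addition to the poorly soluble lithium carboxylate may be incomplete. The fallback goes through an isolable acyl derivative, sets out from 1 and returns at 3. Acid 1 with 1,1'-carbonyldiimidazole and then MeNHOMe·HCl (CH2Cl2, rt) gives N-methoxy-N,13-dimethyltetradecanamide F9. MeMgBr (THF, 0 °C) should convert F9 into 3 through the chelated tetrahedral intermediate.

**Further compounds**

F1 | step 3 | 5-(1-hydroxy-13-methyltetradecylidene)-2,2-dimethyl-1,3-dioxane-4,6-dione | CC(C)CCCCCCCCCCCC(O)=C1C(=O)OC(C)(C)OC1=O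
F2 | step 3 | methyl (S)-2,3-dihydroxypropanoate | COC(=O)[C@@H](O)CO
F3 | step 3 | methyl (S)-2-hydroxy-3-(trityloxy)propanoate | COC(=O)[C@@H](O)COC(c1ccccc1)(c1ccccc1)c1ccccc1
F4 | step 3 | methyl (S)-2-[(15-methyl-3-oxohexadecanoyl)oxy]-3-(trityloxy)propanoate | CC(C)CCCCCCCCCCCC(=O)CC(=O)O[C@@H](COC(c1ccccc1)(c1ccccc1)c1ccccc1)C(=O)OC
F5 | step 3 | (5S)-4-hydroxy-3-(13-methyltetradecanoyl)-5-[(trityloxy)methyl]furan-2(5H)-one | CC(C)CCCCCCCCCCCC(=O)C1=C(O)[C@H](COC(c2ccccc2)(c2ccccc2)c2ccccc2)OC1=O
F6 | step 2 | (R)-N-methoxy-N-methyloxirane-2-carboxamide | CON(C)C(=O)[C@H]1CO1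
F7 | step 2 | (R)-1-(oxiran-2-yl)ethan-1-one | CC(=O)[C@H]1CO1
F8 | step 2 | 1-(1H-benzotriazol-1-yl)-13-methyltetradecan-1-one | CC(C)CCCCCCCCCCCC(=O)n1nnc2ccccc12
F9 | step 1 | N-methoxy-N,13-dimethyltetradecanamide | CC(C)CCCCCCCCCCCC(=O)N(C)OC
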